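The plan cuts the O1–C2 bond of ring C. In kaempferol 3-O-sulfate the ring oxygen O1 sits on C2 and the sulfated oxygen on the adjacent C3. A C2,C3 cyclic sulfate therefore supplies both the leaving group on C2 and the finished ester on O3. Precursor 8 is the trans cyclic sulfate of a chalcone diol. Its C3 bears the ring A aroyl group, its C2 bears the 4-benzyloxyphenyl ring B, and the future O1 on C8a is masked as a silyl ether. Fluoride frees this phenoxide, which displaces the benzylic C2–O bond. One operation closes ring C and leaves the sulfur as monoester on O3, so no separate regioselective sulfation is needed.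

Key step: step 7

Remark on stereochemistry: steps 4 to 7 are run on racemates because step 8 removes both stereocentres; names and SMILES show one enantiomer, and the trans (4R,5S) cyclic sulfate maps onto the trans (2R,3R) chromanone through one inversion at the benzylic carbon.
Remark on the salt form: the ring closure delivers the sulfate monoester as its caesium salt, not as the free acid, which would catalyse its own hydrolysis; the salt is carried through steps 8 and 9 and the proton form of the target is released only in the last operation.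
Remark on the precursor: 8 is a p-alkoxybenzylic sulfate diester and ionises easily; the donor ring B is kept because it steers the closure to C2 and later eases hydride loss from C2, and the lability is met by a cold buffered oxidation, no storage, and MeCN instead of a nucleophilic amide solvent in step 7.

Step 1
Reactants: 1 2',4',6'-trihydroxyacetophenone
Product: 2 4',6'-bis(benzyloxy)-2'-hydroxyacetophenone
Conditions: BnBr (2.1 equiv), K2CO3 (2.2 equiv), acetone, reflux
Reagents that add atoms: benzyl bromide, BrCc1ccccc1
Why: Williamson ether synthesis; once the 4'-hydroxyl and one of the two equivalent ortho hydroxyls are benzylated, the last hydroxyl is held in a hydrogen bond to the acetyl carbonyl and is not alkylated by a weak base and a limited amount of halide.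

Step 2
Reactants: 2 4',6'-bis(benzyloxy)-2'-hydroxyacetophenone; 3 4-(benzyloxy)benzaldehyde
Product: 4 (E)-4,4',6'-tris(benzyloxy)-2'-hydroxychalcone
Conditions: KOH, EtOH–THF–H2O, rt; then cold aq HCl
Reagents that add atoms: none
Why: Claisen–Schmidt condensation (crossed aldol, then E1cB loss of water) of a methyl ketone with a non-enolisable aldehyde gives the conjugated E-enone under thermodynamic control, and the strongly basic medium holds the product as its open phenoxide instead of the flavanone.

Step 3
Reactants: 4 (E)-4,4',6'-tris(benzyloxy)-2'-hydroxychalcone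
Product: 5 (E)-4,4',6'-tris(benzyloxy)-2'-(tert-butyldimethylsilyloxy)chalcone
Conditions: TBSCl, imidazole, DMF, rt
Reagents that add atoms: tert-butyldimethylsilyl chloride, C[Si](C)(Cl)C(C)(C)C
Why: Imidazole-promoted O-silylation of a phenol; only one hydroxyl is free, and the mild base at room temperature should not trigger the oxa-Michael closure to the flavanone.

Step 4
Reactants: 5 (E)-4,4',6'-tris(benzyloxy)-2'-(tert-butyldimethylsilyloxy)chalcone
Product: 6 rac-(2R,3S)-1-[2,4-bis(benzyloxy)-6-(tert-butyldimethylsilyloxy)phenyl]-3-[4-(benzyloxy)phenyl]-2,3-dihydroxypropan-1-one (threo)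
Conditions: K2OsO2(OH)4 (2 mol %), NMO, citric acid, THF–t-BuOH–H2O, rt
Reagents that add atoms: N-methylmorpholine N-oxide, C[N+]1([O-])CCOCC1; water, O
Why: Catalytic OsO4/NMO syn-dihydroxylation in its citric acid-buffered form for electron-poor alkenes; suprafacial delivery of both oxygens to the E-alkene fixes the threo (2R,3S) relationship as a racemate, and the slightly acidic medium suppresses retro-aldol cleavage and migration of the silyl group to the new hydroxyls.

Step 5
Reactants: 6 rac-(2R,3S)-diol
Product: 7 rac-(4R,5S)-4-[2,4-bis(benzyloxy)-6-(tert-butyldimethylsilyloxy)benzoyl]-5-[4-(benzyloxy)phenyl]-1,3,2-dioxathiolane 2-oxide (trans, both epimers at sulfur)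
Conditions: SOCl2, Et3N, CH2Cl2, −20 → 0 °C
Reagents that add atoms: thionyl chloride, O=S(Cl)Cl
Why: Cyclic sulfite formation from a 1,2-diol; no C–O bond is broken, so the threo diol gives the trans ring, the new centre at sulfur arises as both epimers that converge in step 6, and excess base at low temperature keeps HCl away from the p-alkoxybenzylic position.

Step 6
Reactants: 7 rac-trans cyclic sulfite
Product: 8 rac-(4R,5S)-4-[2,4-bis(benzyloxy)-6-(tert-butyldimethylsilyloxy)benzoyl]-5-[4-(benzyloxy)phenyl]-1,3,2-dioxathiolane 2,2-dioxide (trans)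
Conditions: RuCl3·xH2O (0.5 mol %), NaIO4 (1.3 equiv), CH2Cl2–MeCN–pH 7 buffer, 0 °C, short contact; cold extraction, short silica pad, used at once
Reagents that add atoms: sodium periodate, [Na+].[O-]I(=O)(=O)=O
Why: RuO4-catalysed oxidation of a cyclic sulfite to the cyclic sulfate (tetravalent to hexavalent sulfur); oxygen transfer to sulfur is much faster than attack of RuO4 on benzyl ethers or arenes, so a small catalyst charge, a slight excess of NaIO4 and a short time at 0 °C should spare them, and the carbon stereocentres are not involved.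

Step 7
Reactants: 8 rac-trans cyclic sulfate
Product: 10 caesium rac-(2R,3R)-5,7-bis(benzyloxy)-2-[4-(benzyloxy)phenyl]-4-oxochroman-3-yl sulfate (2,3-trans), via caesium phenoxide 9 (not isolated)
Conditions: CsF (1.05 equiv, dried), MeCN (0.01 M), 0 °C → rt
Reagents that add atoms: caesium fluoride, [Cs+].[F-]
Why: Proposed new method: fluoride attacks silicon of the aryl silyl ether (the ortho-acyl phenoxide is a good leaving group), and the caesium phenoxide 9 displaces the benzylic C2–O bond of the cyclic sulfate from the rear in an SN2 process, so that O1–C2 forms, the C3–O–S linkage is never touched and the sulfur ends as the monoester anion on O3. The closest known reaction types are the opening of 1,2-cyclic sulfates by external nucleophiles to β-substituted sulfate monoesters and the closure of 2'-hydroxychalcone epoxides to trans-dihydroflavonols; a phenoxide tethered to an α-keto cyclic sulfate has not been shown. Ring C closes in the 6-exo-tet mode, the breaking C2–O bond lying outside the new ring. C2 is set by inversion of the 5S centre of the trans cyclic sulfate while C3 is carried over unchanged, which gives the 2,3-trans (2R,3R) relationship, and any leakage through ionisation is harmless because step 8 removes both centres. The selectivity needed is attack at C2 rather than at the carbonyl-activated C3 (5-exo-tet), and it is secured by the 4-benzyloxyphenyl donor, which loosens the benzylic C–O bond, while one equivalent of sparingly soluble CsF at high dilution keeps fluoride from competing at carbon and suppresses intermolecular alkylation. If proton loss from the acidic C3 position with β-elimination runs first, conjugate re-addition of the phenoxide at C2 leads to the same constitution.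

Step 8
Reactants: 10 caesium rac-trans-flavanon-3-yl sulfate
Product: 11 caesium 5,7-bis(benzyloxy)-2-[4-(benzyloxy)phenyl]-4-oxo-4H-chromen-3-yl sulfate
Conditions: DDQ, 1,4-dioxane–MeCN, 90 °C
Reagents that add atoms: none
Why: DDQ dehydrogenation of a flavanone to a flavone; hydride is lost from C2, which is benzylic, attached to O1 and supported by the para-benzyloxy donor, the acidic C3 proton follows, and the non-basic sulfate anion is inert to the quinone in this neutral medium, so C2=C3 forms with the ester in place and both stereocentres vanish.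

Step 9
Reactants: 11 caesium tri-O-benzylkaempferol 3-sulfate
Product: 13 kaempferol 3-O-sulfate, via caesium kaempferol 3-sulfate 12 (not isolated)
Conditions: H2 (1 atm), Pd/C, THF–MeOH, rt; filter; then aq HCl (1.0 equiv), 0 °C, C18 desalting, freeze-drying
Reagents that add atoms: none
Why: Catalytic hydrogenolysis of aryl benzyl ethers runs under neutral conditions that sulfate monoester salts and the flavone C2=C3 bond tolerate, and one equivalent of cold dilute acid followed by reversed-phase desalting exchanges the cation for a proton without the heat and acid strength that hydrolysis of the ester needs.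

Compound list
1 | 2',4',6'-trihydroxyacetophenone | CC(=O)c1c(O)cc(O)cc1O | starting material
2 | 4',6'-bis(benzyloxy)-2'-hydroxyacetophenone | CC(=O)c1c(O)cc(OCc2ccccc2)cc1OCc1ccccc1 | intermediate
3 | 4-(benzyloxy)benzaldehyde | O=Cc1ccc(OCc2ccccc2)cc1 | starting material
4 | (E)-4,4',6'-tris(benzyloxy)-2'-hydroxychalcone | O=C(/C=C/c1ccc(OCc2ccccc2)cc1)c1c(O)cc(OCc2ccccc2)cc1OCc1ccccc1 | intermediate
5 | (E)-4,4',6'-tris(benzyloxy)-2'-(tert-butyldimethylsilyloxy)chalcone | O=C(/C=C/c1ccc(OCc2ccccc2)cc1)c1c(O[Si](C)(C)C(C)(C)C)cc(OCc2ccccc2)cc1OCc1ccccc1 | intermediate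
6 | rac-(2R,3S)-1-[2,4-bis(benzyloxy)-6-(tert-butyldimethylsilyloxy)phenyl]-3-[4-(benzyloxy)phenyl]-2,3-dihydroxypropan-1-one | O=C(c1c(O[Si](C)(C)C(C)(C)C)cc(OCc2ccccc2)cc1OCc1ccccc1)[C@H](O)[C@@H](O)c1ccc(OCc2ccccc2)cc1 | intermediate
7 | rac-(4R,5S)-4-[2,4-bis(benzyloxy)-6-(tert-butyldimethylsilyloxy)benzoyl]-5-[4-(benzyloxy)phenyl]-1,3,2-dioxathiolane 2-oxide (both epimers at sulfur) | O=C(c1c(O[Si](C)(C)C(C)(C)C)cc(OCc2ccccc2)cc1OCc1ccccc1)[C@@H]1OS(=O)O[C@H]1c1ccc(OCc2ccccc2)cc1 | intermediate
8 | rac-(4R,5S)-4-[2,4-bis(benzyloxy)-6-(tert-butyldimethylsilyloxy)benzoyl]-5-[4-(benzyloxy)phenyl]-1,3,2-dioxathiolane 2,2-dioxide (trans) | O=C(c1c(O[Si](C)(C)C(C)(C)C)cc(OCc2ccccc2)cc1OCc1ccccc1)[C@@H]1OS(=O)(=O)O[C@H]1c1ccc(OCc2ccccc2)cc1 | intermediate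
9 | caesium 3,5-bis(benzyloxy)-2-{rac-(4R,5S)-5-[4-(benzyloxy)phenyl]-2,2-dioxo-1,3,2-dioxathiolane-4-carbonyl}phenoxide (not isolated) | [Cs+].O=C(c1c([O-])cc(OCc2ccccc2)cc1OCc1ccccc1)[C@@H]1OS(=O)(=O)O[C@H]1c1ccc(OCc2ccccc2)cc1 | intermediate
10 | caesium rac-(2R,3R)-5,7-bis(benzyloxy)-2-[4-(benzyloxy)phenyl]-4-oxochroman-3-yl sulfate (2,3-trans) | [Cs+].O=C1c2c(OCc3ccccc3)cc(OCc3ccccc3)cc2O[C@H](c2ccc(OCc3ccccc3)cc2)[C@H]1OS(=O)(=O)[O-] | intermediate
11 | caesium 5,7-bis(benzyloxy)-2-[4-(benzyloxy)phenyl]-4-oxo-4H-chromen-3-yl sulfate | [Cs+].O=c1c(OS(=O)(=O)[O-])c(-c2ccc(OCc3ccccc3)cc2)oc2cc(OCc3ccccc3)cc(OCc3ccccc3)c12 | intermediate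
12 | caesium 5,7-dihydroxy-2-(4-hydroxyphenyl)-4-oxo-4H-chromen-3-yl sulfate (not isolated) | [Cs+].O=c1c(OS(=O)(=O)[O-])c(-c2ccc(O)cc2)oc2cc(O)cc(O)c12 | intermediate
13 | kaempferol 3-O-sulfate, 5,7-dihydroxy-2-(4-hydroxyphenyl)-4-oxo-4H-chromen-3-yl hydrogen sulfate | O=c1c(OS(=O)(=O)O)c(-c2ccc(O)cc2)oc2cc(O)cc(O)c12 | target

Total step count: 9. Longest linear sequence: 9 steps (1 → 13); 3 enters in step 2.

Steps most likely to fail

Step 7 (Proposed new method).
- **Risk:** closure at the carbonyl-activated C3 in the five-membered mode, capture of the easily ionised benzylic carbon by fluoride or solvent, or aroyl migration after ionisation.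
- **Fallback (known chemistry, sulfate installed last):** it sets out from chalcone 4. Catalytic I2 in DMSO at 130 °C cyclises 4 oxidatively to 5,7,4'-tri-O-benzylapigenin F1. Dimethyldioxirane in acetone–CH2Cl2 at 0 °C epoxidises C2=C3 to tri-O-benzylapigenin 2,3-epoxide F2. A trace of p-TsOH isomerises this to 5,7,4'-tri-O-benzylkaempferol F3. Sulfation of its only free hydroxyl with SO3·pyridine in pyridine, followed by neutralisation with Cs2CO3, comes back to the route at 11.

Step 6.
- **Risk:** over-oxidation of benzyl ethers and electron-rich rings by RuO4, and hydrolytic opening through ionisation of the p-alkoxybenzylic C–O bond during the aqueous oxidation or on silica.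
- **Fallback:** it sets out from cyclic sulfite 7 and gives up the oxidation. CsF in MeCN (rt to 50 °C) frees the phenoxide, which opens the sulfite at the benzylic carbon; benzylic opening of aryl-substituted cyclic sulfites by nucleophiles is known. This gives caesium rac-trans-5,7,4'-tri-O-benzylflavanon-3-yl sulfite F4. One equivalent of cold aq HCl expels SO2 and leaves rac-trans-5,7,4'-tri-O-benzyldihydrokaempferol F5. Sulfation of its secondary hydroxyl with SO3·pyridine and neutralisation with Cs2CO3 comes back to the route at 10.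

Step 8.
- **Risk:** sluggish hydride transfer from a poorly soluble salt, thermal solvolysis of the sulfate ester, or oxidative loss of benzyl groups.
- **Fallback:** it reverses the order of the last two operations and sets out from 10. Hydrogenolysis (H2, Pd/C, THF–MeOH) gives caesium rac-trans-dihydrokaempferol 3-sulfate F6. I2 in pyridine at 90 °C, the iodination–dehydroiodination used to turn free-phenolic flavanones into flavones, then dehydrogenates it in a basic medium that protects the sulfate. This comes back to the route at 12.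

Further compounds
F1 | step 7 | 5,7-bis(benzyloxy)-2-[4-(benzyloxy)phenyl]-4H-chromen-4-one (5,7,4'-tri-O-benzylapigenin) | O=c1cc(-c2ccc(OCc3ccccc3)cc2)oc2cc(OCc3ccccc3)cc(OCc3ccccc3)c12
F2 | step 7 | rac-4,6-bis(benzyloxy)-1a-[4-(benzyloxy)phenyl]-1a,7a-dihydro-7H-oxireno[2,3-b]chromen-7-one (tri-O-benzylapigenin 2,3-epoxide, cis-fused) | O=C1c2c(OCc3ccccc3)cc(OCc3ccccc3)cc2O[C@@]2(c3ccc(OCc4ccccc4)cc3)O[C@@H]12
F3 | step 7 | 5,7-bis(benzyloxy)-2-[4-(benzyloxy)phenyl]-3-hydroxy-4H-chromen-4-one (5,7,4'-tri-O-benzylkaempferol) | O=c1c(O)c(-c2ccc(OCc3ccccc3)cc2)oc2cc(OCc3ccccc3)cc(OCc3ccccc3)c12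
F4 | step 6 | caesium rac-(2R,3R)-5,7-bis(benzyloxy)-2-[4-(benzyloxy)phenyl]-4-oxochroman-3-yl sulfite | [Cs+].O=C1c2c(OCc3ccccc3)cc(OCc3ccccc3)cc2O[C@H](c2ccc(OCc3ccccc3)cc2)[C@H]1OS(=O)[O-]
F5 | step 6 | rac-(2R,3R)-5,7-bis(benzyloxy)-2-[4-(benzyloxy)phenyl]-3-hydroxychroman-4-one (5,7,4'-tri-O-benzyldihydrokaempferol) | O=C1c2c(OCc3ccccc3)cc(OCc3ccccc3)cc2O[C@H](c2ccc(OCc3ccccc3)cc2)[C@H]1O
F6 | step 8 | caesium rac-(2R,3R)-5,7-dihydroxy-2-(4-hydroxyphenyl)-4-oxochroman-3-yl sulfate (dihydrokaempferol 3-sulfate) | [Cs+].O=C1c2c(O)cc(O)cc2O[C@H](c2ccc(O)cc2)[C@H]1OS(=O)(=O)[O-]
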